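**Plan**

- Enabling feature: the furan ring has O1 flanked by C2 (acid chain) and C5 (pentyl), CH3 on C3 and H on C4. This is the carbon pattern of a C14=C15(CH3)–C16=C17 diene inside an unbranched C22 ester, and adding O2 to the diene termini then removing H2O gives exactly this ring.
- Cuts: O1–C2 and O1–C5 go back through a 1,2-dioxine to the diene. C16=C17 (Julia–Kocienski) and C14=C15 (Wittig) are cut next, leaving a C14 aldehyde ester, a C3 formyl ylide and a C6 sulfone.
- Forward: tetradecanedioic acid is desymmetrised to the aldehyde ester and the chain grows C14 → C16 (+CH3) → C22. Singlet oxygen then closes the six-membered peroxide ring, base followed by acid convert it into the furan, and saponification ends the route.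
- Stereochemistry: the target has none. The two E alkenes come from the stabilised ylide and the tetrazolyl sulfone. The two cis stereocentres of the racemic peroxide follow from suprafacial addition and disappear on aromatisation.

Key step: step 8

Remark: locants C1–C22 count the docosanoate chain from the carboxyl carbon, and every chiral compound of the route is a racemate of which one enantiomer is drawn.

**Route**

Step 1
Reactants: 1 tetradecanedioic acid
Product: 2 14-methoxy-14-oxotetradecanoic acid (monomethyl tetradecanedioate)
Conditions: MeOH (1.5 equiv), H2SO4 (cat.), toluene, 80 °C, stopped at partial conversion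
Reagents that add atoms: methanol, CO
Why: Fischer esterification with limiting methanol should give the statistical half-ester; unreacted diacid is filtered off, over-esterified material is removed by chromatography, and both can be recycled.

Step 2
Reactants: 2 14-methoxy-14-oxotetradecanoic acid
Product: 3 methyl 14-hydroxytetradecanoate
Conditions: BH3·THF (1.1 equiv), THF, −15 °C → rt; aqueous work-up
Reagents that add atoms: none
Why: In this chemoselective borane reduction the free acid is activated as an acyloxyborane and reduced far faster than the methyl ester.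

Step 3
Reactants: 3 methyl 14-hydroxytetradecanoate
Product: 4 methyl 14-oxotetradecanoate
Conditions: TEMPO (10 mol %), PhI(OAc)2 (1.1 equiv), CH2Cl2, rt
Reagents that add atoms: none
Why: Oxoammonium (TEMPO) oxidation of a primary alcohol in a water-free medium should stop at the aldehyde and leave the ester untouched.

Step 4
Reactants: 4 methyl 14-oxotetradecanoate; 5 2-(triphenylphosphoranylidene)propanal
Product: 6 methyl (14E)-15-methyl-16-oxohexadec-14-enoate
Conditions: toluene, 90 °C
Reagents that add atoms: none
Why: Wittig olefination with a stabilised, α-branched formyl ylide passes through the less crowded trans-oxaphosphetane and should give the E enal, whose conjugated and hindered aldehyde reacts too slowly for a second homologation.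

Step 5
Reactants: 7 1-bromohexane; 8 1-phenyl-1H-tetrazole-5-thiol
Product: 9 5-(hexylsulfanyl)-1-phenyl-1H-tetrazole
Conditions: K2CO3 (1.5 equiv), acetone, reflux
Reagents that add atoms: none
Why: This is an SN2 S-alkylation of the soft tetrazolethiolate by an unhindered primary bromide.

Step 6
Reactants: 9 5-(hexylsulfanyl)-1-phenyl-1H-tetrazole
Product: 10 5-(hexane-1-sulfonyl)-1-phenyl-1H-tetrazole
Conditions: 30 % aq. H2O2 (excess), (NH4)6Mo7O24·4H2O (10 mol %), EtOH, 0 °C → rt
Reagents that add atoms: hydrogen peroxide, OO
Why: Molybdate-catalysed peroxide oxidation of a sulfide to the sulfone is the usual entry to Julia–Kocienski reagents, and no other oxidisable group is present.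

Step 7
Reactants: 6 methyl (14E)-15-methyl-16-oxohexadec-14-enoate; 10 5-(hexane-1-sulfonyl)-1-phenyl-1H-tetrazole
Product: 12 methyl (14E,16E)-15-methyldocosa-14,16-dienoate, via potassium sulfonyl carbanion 11 (not isolated)
Conditions: 10 (1.2 equiv), KN(SiMe3)2 (1.15 equiv), DME, −55 °C; then 6, −55 °C → rt
Reagents that add atoms: none
Why: In this Julia–Kocienski olefination the pre-formed carbanion 11 adds to the aldehyde of 6 faster than to its ester, and Smiles transfer of the tetrazole followed by anti loss of SO2 and tetrazololate from the anti adduct (open transition state favoured by K+ in DME) should give the E C16=C17 alkene without disturbing C14=C15.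

Step 8
Reactants: 12 methyl (14E,16E)-15-methyldocosa-14,16-dienoate
Product: 13 methyl 13-[(3R*,6S*)-4-methyl-6-pentyl-3,6-dihydro-1,2-dioxin-3-yl]tridecanoate (cis, racemic)
Conditions: O2 (bubbled), 5,10,15,20-tetraphenylporphyrin (1 mol %), white LED (>400 nm), CH2Cl2, −10 °C
Reagents that add atoms: dioxygen, O=O
Why: Energy transfer from the excited porphyrin gives singlet oxygen, which adds as the 2π component across C14 and C17 of the s-cis conformer of 12 in a concerted suprafacial [4+2] cycloaddition, the classical photooxygenation of acyclic (E,E)-1,3-dienes to 3,6-dihydro-1,2-dioxines. The six-membered O1–O2–C3–C4=C5–C6 ring closes by cycloaddition, both C–O bonds forming in one event while the O–O bond is kept and the new C15=C16 alkene is locked Z inside the ring. The configurations at dioxine C3 and C6 are dictated by the alkene geometries: with both double bonds E the two chains occupy the outer diene positions and are carried to the same ring face (cis), and the product is racemic because the diene faces are enantiotopic and no chiral influence is present. The selectivity needed is periselectivity, [4+2] against the Schenck ene reaction at C13–H, C18–H and the C15 methyl group and against [2+2] dioxetane formation. The substrate helps because only hydrogens sit at the inner positions of C14 and C17, so the s-cis form is unhindered, and because the C15 methyl group clashes with C17–H in the s-trans form and raises the diene HOMO, while an aprotic, weakly polar solvent gives no support to zwitterionic side paths. Neither stereocentre survives step 9, so any loss of stereospecificity here would not change the final furan.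

Step 9
Reactants: 13 methyl 13-[(3R*,6S*)-4-methyl-6-pentyl-3,6-dihydro-1,2-dioxin-3-yl]tridecanoate
Product: 16 methyl 13-(3-methyl-5-pentylfuran-2-yl)tridecanoate, via major hydroxy enone 14 (not isolated), via minor hydroxy enone 15 (not isolated)
Conditions: Et3N (1.0 equiv), CH2Cl2, 0 °C → rt; evaporate; p-TsOH·H2O (10 mol %), 4 Å MS, CH2Cl2, rt, N2, dark
Reagents that add atoms: none
Why: In the Kornblum–DeLaMare rearrangement the amine removes a peroxide α-hydrogen (preferably the less hindered one at dioxine C6) with O–O heterolysis, the ring-derived Z alkene keeps OH and C=O within reach, and acid-catalysed cyclodehydration takes both regioisomeric hydroxy enones to the same aromatic furan.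

Step 10
Reactants: 16 methyl 13-(3-methyl-5-pentylfuran-2-yl)tridecanoate
Product: 18 13-(3-methyl-5-pentylfuran-2-yl)tridecanoic acid, via lithium carboxylate 17 (not isolated)
Conditions: LiOH·H2O (3 equiv), degassed THF–MeOH–H2O, rt; then 1 M HCl to pH 4, 0 °C, N2
Reagents that add atoms: lithium hydroxide, [Li+].[OH-]
Why: Saponification (BAc2) of an unhindered methyl ester leaves the base-stable furan intact, and short, cold acidification under inert gas limits acid and autoxidative damage to the electron-rich ring.

**Compound list**

1 | tetradecanedioic acid | OC(=O)CCCCCCCCCCCCC(=O)O | starting material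
2 | 14-methoxy-14-oxotetradecanoic acid | OC(=O)CCCCCCCCCCCCC(=O)OC | intermediate
3 | methyl 14-hydroxytetradecanoate | OCCCCCCCCCCCCCC(=O)OC | intermediate
4 | methyl 14-oxotetradecanoate | O=CCCCCCCCCCCCCC(=O)OC | intermediate
5 | 2-(triphenylphosphoranylidene)propanal | CC(C=O)=P(c1ccccc1)(c1ccccc1)c1ccccc1 | starting material
6 | methyl (14E)-15-methyl-16-oxohexadec-14-enoate | O=C/C(C)=C/CCCCCCCCCCCCC(=O)OC | intermediate
7 | 1-bromohexane | CCCCCCBr | starting material
8 | 1-phenyl-1H-tetrazole-5-thiol | SC1=NN=NN1c1ccccc1 | starting material
9 | 5-(hexylsulfanyl)-1-phenyl-1H-tetrazole | CCCCCCSc1nnnn1-c1ccccc1 | intermediate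
10 | 5-(hexane-1-sulfonyl)-1-phenyl-1H-tetrazole | CCCCCCS(=O)(=O)c1nnnn1-c1ccccc1 | intermediate
11 | potassium 1-[(1-phenyl-1H-tetrazol-5-yl)sulfonyl]hexan-1-ide | [K+].CCCCC[CH-]S(=O)(=O)c1nnnn1-c1ccccc1 | intermediate
12 | methyl (14E,16E)-15-methyldocosa-14,16-dienoate | CCCCC/C=C/C(C)=C/CCCCCCCCCCCCC(=O)OC | intermediate
13 | methyl 13-[(3R*,6S*)-4-methyl-6-pentyl-3,6-dihydro-1,2-dioxin-3-yl]tridecanoate (cis, racemic) | CCCCC[C@@H]1OO[C@H](CCCCCCCCCCCCC(=O)OC)C(C)=C1 | intermediate
14 | methyl (14R*,15Z)-14-hydroxy-15-methyl-17-oxodocos-15-enoate (racemic) | CCCCCC(=O)/C=C(C)\[C@H](O)CCCCCCCCCCCCC(=O)OC | intermediate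
15 | methyl (15Z,17S*)-17-hydroxy-15-methyl-14-oxodocos-15-enoate (racemic) | CCCCC[C@H](O)/C=C(C)\C(=O)CCCCCCCCCCCCC(=O)OC | intermediate
16 | methyl 13-(3-methyl-5-pentylfuran-2-yl)tridecanoate | CCCCCc1cc(C)c(CCCCCCCCCCCCC(=O)OC)o1 | intermediate
17 | lithium 13-(3-methyl-5-pentylfuran-2-yl)tridecanoate | [Li+].CCCCCc1cc(C)c(CCCCCCCCCCCCC(=O)[O-])o1 | intermediate
18 | 13-(3-methyl-5-pentylfuran-2-yl)tridecanoic acid | CCCCCc1cc(C)c(CCCCCCCCCCCCC(=O)O)o1 | target

**Step count**

Total steps: 10. Longest linear sequence: 8 (steps 1–4 and 7–10); steps 5 and 6 build the sulfone side arm.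

**Steps most likely to fail**

Step 8. Periselectivity may drift toward Schenck ene hydroperoxidation. The C15 methyl group and the C13 methylene lie on the same side of the trisubstituted alkene, an arrangement that suits hydrogen abstraction by singlet oxygen. Long irradiation may also degrade the peroxide. The fallback sets out from 12 and delivers the ring oxygen one C–O bond at a time. Buffered mCPBA (NaHCO3, CH2Cl2, 0 °C) should epoxidise the more electron-rich C14=C15 alkene to the vinyl oxirane methyl 13-{(2R*,3R*)-3-[(1E)-hept-1-en-1-yl]-3-methyloxiran-2-yl}tridecanoate F1. Cu(hfacac)2-catalysed vinyl-oxirane ring expansion (toluene, heat) then moves the oxygen from C15 to C17 and gives methyl 13-(3-methyl-5-pentyl-2,5-dihydrofuran-2-yl)tridecanoate F2. DDQ dehydrogenation comes back to the route at 16.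

Step 7. E selectivity at C16=C17 may erode through a less ordered addition to the conjugated aldehyde, and carbanion may be lost by proton transfer from the ester α-position. The fallback sets out from 6 and moves the bond construction from C16=C17 to C17–C18. Takai olefination (CHI3, CrCl2, THF, 0 °C) should give the dienyl iodide methyl (14E,16E)-17-iodo-15-methylheptadeca-14,16-dienoate F3. Hydroboration of 1-pentene with 9-BBN-H furnishes 9-pentyl-9-borabicyclo[3.3.1]nonane F4. B-alkyl Suzuki–Miyaura coupling of the two (PdCl2(dppf), Cs2CO3, DMF–THF–H2O, rt) proceeds with retention of alkene geometry and comes back at 12.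

Step 9. Deprotonation of a purely alkyl-substituted peroxide by a tertiary amine may be slow enough for O–O homolysis to compete. The electron-rich furan may also suffer acid-induced ring opening or autoxidation during dehydration. The fallback sets out from 13 and replaces the base-induced redox isomerisation by separate reduction and oxidation. Zn dust and AcOH in CH2Cl2 cleave only the O–O bond to give methyl (14R*,15Z,17S*)-14,17-dihydroxy-15-methyldocos-15-enoate F5. MnO2 in CH2Cl2 then oxidises either allylic carbinol, which leads back to 14 and 15, and the acid stage of step 9 carries these on to 16.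

**Further compounds**

F1 | step 8 | methyl 13-{(2R*,3R*)-3-[(1E)-hept-1-en-1-yl]-3-methyloxiran-2-yl}tridecanoate (racemic, heptenyl and ester chain trans) | CCCCC/C=C/[C@@]1(C)O[C@@H]1CCCCCCCCCCCCC(=O)OC
F2 | step 8 | methyl 13-(3-methyl-5-pentyl-2,5-dihydrofuran-2-yl)tridecanoate (configuration at C2 and C5 not controlled and not needed) | CCCCCC1C=C(C)C(CCCCCCCCCCCCC(=O)OC)O1
F3 | step 7 | methyl (14E,16E)-17-iodo-15-methylheptadeca-14,16-dienoate | I/C=C/C(C)=C/CCCCCCCCCCCCC(=O)OC
F4 | step 7 | 9-pentyl-9-borabicyclo[3.3.1]nonane | CCCCCB1C2CCCC1CCC2
F5 | step 9 | methyl (14R*,15Z,17S*)-14,17-dihydroxy-15-methyldocos-15-enoate (racemic) | CCCCC[C@H](O)/C=C(C)\[C@H](O)CCCCCCCCCCCCC(=O)OC
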